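C16 and C19 are joined three times: through C20 (CMe2), through O17–C18 and through C15–C14–C13. Taking out O17 and bonding C16 to C18 turns rings C and D into a 7,7-dimethylbicyclo[3.1.1]heptan-6-one, which has a mirror plane while C13 and C15 are both CH2.
That meso cyclobutanone is disconnected by an intramolecular ketene–alkene [2+2] to a 7-methyloct-6-enoyl chloride with C14 masked as a dithiane, built from 1,3-dithiane, 2-(2-bromoethyl)-1,3-dioxolane and prenyl bromide.
Forward: a desymmetrising Baeyer–Villiger oxidation inserts O17 and fixes C16 and C19; β-elimination opens the lactone to a 5-carboxycyclohexenone in which only C13 can enolise; C13 takes a vinyl group (C7) and then C12 anti to C18; after C18 reduction an oxa-Michael addition re-closes ring D.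
Ring B comes from acrylate ring-closing metathesis; ring A from a Diels–Alder reaction of the spiro enoate with a 2-ethoxydiene made from the (S)-Roche ester (C2 from the chiral pool, C7/C8 cis from suprafacial addition, C4 by equilibration beside a temporary C5 ketone), then C5 deoxygenation and oxidation of C3.
Ring order: ring C with the four-membered ring; ring D (as lactone, opened, re-closed as ether); ring B; ring A.

Key step: step 6

Remark: atom labels follow the target SMILES with carbonyl and hydroxyl oxygens uncounted (C1–C3 propanoic acid, C4–C9 ring A, C10 lactone C=O, O11, C12, spiro C13, C14 ketone, C15, C16, O17, C18, C19, C20 = CMe2). Assumption: the sense of induction in step 8 cannot be predicted for this ketone, so the ligand antipode that gives the (1R,5S) lactone is to be selected by running both.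

Step 1
Reactants: 1 1,3-dithiane; 2 2-(2-bromoethyl)-1,3-dioxolane
Product: 4 2-[2-(1,3-dioxolan-2-yl)ethyl]-1,3-dithiane, via 2-lithio-1,3-dithiane 3 (not isolated)
Conditions: n-BuLi, THF, −30 °C; then 2, −78 °C → rt
Reagents that add atoms: none
Why: Corey–Seebach alkylation in which the sulfur-stabilised C2 anion displaces the primary bromide by SN2; the less reactive electrophile is used first, while the anion is unhindered.

Step 2
Reactants: 4 2-[2-(1,3-dioxolan-2-yl)ethyl]-1,3-dithiane; 5 1-bromo-3-methylbut-2-ene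
Product: 7 2-[2-(1,3-dioxolan-2-yl)ethyl]-2-(3-methylbut-2-en-1-yl)-1,3-dithiane, via 2-lithio dithiane 6 (not isolated)
Conditions: n-BuLi, THF, −20 °C; then 5, −78 → 0 °C
Reagents that add atoms: none
Why: second Corey–Seebach alkylation, where the hindered tertiary anion meets the reactive allylic bromide at its primary carbon (SN2 rather than SN2'), so the β,γ-unsaturated ketone is assembled masked and cannot conjugate.

Step 3
Reactants: 7 2-[2-(1,3-dioxolan-2-yl)ethyl]-2-(3-methylbut-2-en-1-yl)-1,3-dithiane
Product: 8 3-[2-(3-methylbut-2-en-1-yl)-1,3-dithian-2-yl]propanal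
Conditions: HCl (2 M aq), THF, rt
Reagents that add atoms: water, O
Why: acid-catalysed acetal hydrolysis; the dithiane needs a thiophile to open and the trisubstituted alkene is not hydrated by dilute acid at room temperature.

Step 4
Reactants: 8 3-[2-(3-methylbut-2-en-1-yl)-1,3-dithian-2-yl]propanal
Product: 9 3-[2-(3-methylbut-2-en-1-yl)-1,3-dithian-2-yl]propanoic acid
Conditions: NaClO2, NaH2PO4, 2-methyl-2-butene (large excess), t-BuOH/H2O, 0 °C → rt
Reagents that add atoms: sodium chlorite, [Na+].[O-]Cl=O
Why: Pinnick oxidation of the aldehyde to the acid, with the excess scavenger alkene consuming HOCl before it can oxidise sulfur or the prenyl double bond.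

Step 5
Reactants: 9 3-[2-(3-methylbut-2-en-1-yl)-1,3-dithian-2-yl]propanoic acid
Product: 10 3-[2-(3-methylbut-2-en-1-yl)-1,3-dithian-2-yl]propanoyl chloride
Conditions: (COCl)2, DMF (cat.), CH2Cl2, 0 °C → rt; evaporate, use crude
Reagents that add atoms: oxalyl chloride, ClC(=O)C(=O)Cl
Why: acid chloride formation through the catalytic chloroiminium species under conditions that leave the dithiane and alkene untouched.

Step 6
Reactants: 10 3-[2-(3-methylbut-2-en-1-yl)-1,3-dithian-2-yl]propanoyl chloride
Product: 12 meso 7,7-dimethylspiro[bicyclo[3.1.1]heptane-3,2'-[1,3]dithian]-6-one, via aldoketene 11 (not isolated)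
Conditions: 10 added over several hours to Et3N (3 equiv), toluene, reflux, final concentration about 0.01 M
Reagents that add atoms: none
Why: Et3N dehydrochlorinates 10 to aldoketene 11, which undergoes an intramolecular, concerted but asynchronous ketene–alkene [2+2] cycloaddition; the closest known reaction type is the bridged-mode cyclisation of 7-methyloct-6-enoyl-derived ketenes to 7,7-dimethylbicyclo[3.1.1]heptan-6-ones. The electrophilic ketene carbon C18 bonds first to the less substituted alkene carbon C16 (a 6-exo-type closure of the temporary ring C18–C19–C13–C14–C15–C16), so positive charge develops on the dimethyl-substituted C20; bonding of C19 to C20 then closes the cyclobutanone and with it ring C (C13–C14–C15–C16–C20–C19). This polarity match is what selects the bridged [3.1.1] mode over the fused bicyclo[3.2.0] alternative, which would place charge on a secondary carbon. The two new stereocentres C16 and C19 are bridgeheads spanned by two one-atom bridges and can only be cis, so a single meso product is expected and regiochemistry is the only selectivity needed here. The C14 dithiane keeps the β,γ-unsaturated ketone masked and its geminal substitution folds the three-atom tether, while slow addition into hot dilute base suppresses ketene dimerisation.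

Step 7
Reactants: 12 meso 7,7-dimethylspiro[bicyclo[3.1.1]heptane-3,2'-[1,3]dithian]-6-one
Product: 13 meso 7,7-dimethylbicyclo[3.1.1]heptane-3,6-dione
Conditions: MeI, CaCO3, MeCN/H2O, 55 °C
Reagents that add atoms: water, O
Why: dithiane hydrolysis by S-methylation and attack of water under neutral, non-oxidising conditions that the strained cyclobutanone tolerates; sulfur has to be removed before any peracid is used.

Step 8
Reactants: 13 meso 7,7-dimethylbicyclo[3.1.1]heptane-3,6-dione
Product: 14 (1R,5S)-8,8-dimethyl-6-oxabicyclo[3.2.1]octane-3,7-dione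
Conditions: Sc(OTf)3 (5 mol %), C2-symmetric N,N'-dioxide ligand from two pipecolic acid 2,6-diisopropylanilide units on a propane-1,3-diyl linker (6 mol %, enantiomer chosen for the configuration of 14), m-CPBA, EtOAc, −20 °C
Reagents that add atoms: m-CPBA, OOC(=O)c1cccc(Cl)c1
Why: catalytic desymmetrising Baeyer–Villiger oxidation, in which strain makes the cyclobutanone far more reactive than the C14 ketone and the chiral trivalent scandium complex differentiates the two enantiotopic bridgehead C–C bonds of the Criegee adduct, so one oxygen insertion with retention at the migrating carbon sets C16 and C19 together.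

Step 9
Reactants: 14 (1R,5S)-8,8-dimethyl-6-oxabicyclo[3.2.1]octane-3,7-dione
Product: 16 methyl (1R)-2,2-dimethyl-5-oxocyclohex-3-ene-1-carboxylate, via DBU carboxylate salt 15 (not isolated)
Conditions: DBU, MeCN, rt; then MeI, rt
Reagents that add atoms: iodomethane, CI
Why: E1cB β-elimination of the C16 carboxylate from the C15 enolate (axial C15–H anti to the axial C16–O bond) followed by O-methylation; C19 is never enolised and the resulting enone has acidic hydrogens only at C13.

Step 10
Reactants: 16 methyl (1R)-2,2-dimethyl-5-oxocyclohex-3-ene-1-carboxylate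
Product: 17 (5R)-5-(hydroxymethyl)-4,4-dimethylcyclohex-2-en-1-ol (both C1 epimers)
Conditions: i-Bu2AlH (3.5 equiv), CH2Cl2, −78 °C; aq. potassium sodium tartrate
Reagents that add atoms: none
Why: hydride reduction in which i-Bu2AlH reduces the enone in the 1,2 sense and the ester to the primary alcohol, bringing C18 to its final oxidation level; the C14 carbinol configuration is irrelevant because it is re-oxidised.

Step 11
Reactants: 17 (5R)-5-(hydroxymethyl)-4,4-dimethylcyclohex-2-en-1-ol
Product: 18 (5R)-5-({[tert-butyl(dimethyl)silyl]oxy}methyl)-4,4-dimethylcyclohex-2-en-1-ol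
Conditions: TBSCl (1.05 equiv), imidazole, CH2Cl2, 0 °C
Reagents that add atoms: tert-butyldimethylsilyl chloride, CC(C)(C)[Si](C)(C)Cl
Why: sterically controlled silylation of the primary C18 hydroxyl over the secondary allylic one, which blocks premature oxa-Michael closure.

Step 12
Reactants: 18 (5R)-5-({[tert-butyl(dimethyl)silyl]oxy}methyl)-4,4-dimethylcyclohex-2-en-1-ol
Product: 19 (5R)-5-({[tert-butyl(dimethyl)silyl]oxy}methyl)-4,4-dimethylcyclohex-2-en-1-one
Conditions: MnO2 (activated, excess), CH2Cl2, rt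
Reagents that add atoms: none
Why: allylic alcohol oxidation restores the C14 enone, and with O17 silylated the enone cannot cyclise and C13 remains the only enolisable position.

Step 13
Reactants: 19 (5R)-5-({[tert-butyl(dimethyl)silyl]oxy}methyl)-4,4-dimethylcyclohex-2-en-1-one
Product: 21 (5R)-5-({[tert-butyl(dimethyl)silyl]oxy}methyl)-6-(1-hydroxyethyl)-4,4-dimethylcyclohex-2-en-1-one (epimers at the two new centres), via lithium enolate 20 (not isolated)
Conditions: LiN(i-Pr)2, THF, −78 °C; CH3CHO, −78 °C; AcOH quench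
Reagents that add atoms: acetaldehyde, CC=O
Why: kinetic deprotonation at C13 (C15 is vinylic, C20 quaternary) and aldol addition to acetaldehyde; both new stereocentres are erased in the next step.

Step 14
Reactants: 21 (5R)-5-({[tert-butyl(dimethyl)silyl]oxy}methyl)-6-(1-hydroxyethyl)-4,4-dimethylcyclohex-2-en-1-one
Product: 23 (5S,6E)-5-({[tert-butyl(dimethyl)silyl]oxy}methyl)-6-ethylidene-4,4-dimethylcyclohex-2-en-1-one, via mesylate 22 (not isolated)
Conditions: MsCl, Et3N, CH2Cl2, 0 °C; then DBU, rt
Reagents that add atoms: none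
Why: mesylation and E1cB elimination give the conjugated ethylidene ketone, which holds C7 as an sp2 carbon with a γ-methyl group ready for deconjugation (its geometry does not matter later).

Step 15
Reactants: 23 (5S,6E)-5-({[tert-butyl(dimethyl)silyl]oxy}methyl)-6-ethylidene-4,4-dimethylcyclohex-2-en-1-one
Product: 25 (5S,6S)-5-({[tert-butyl(dimethyl)silyl]oxy}methyl)-6-ethenyl-6-(hydroxymethyl)-4,4-dimethylcyclohex-2-en-1-one, via lithium trienolate 24 (not isolated)
Conditions: LiN(i-Pr)2, DMPU, THF, −78 °C; CH2O (gas, from cracked paraformaldehyde), −78 °C; AcOH quench at −78 °C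
Reagents that add atoms: formaldehyde, C=O
Why: deconjugative α-hydroxymethylation, in which γ-deprotonation of the ethylidene methyl gives cross-conjugated trienolate 24 and kinetic aldol addition occurs at its α-carbon C13; formaldehyde should enter anti to the neighbouring C19 CH2OTBS group and anti to the axial C20 methyl of the reacting half-chair, which creates the quaternary centre with C12 trans to C18 and the vinyl group cis to it.

Step 16
Reactants: 25 (5S,6S)-5-({[tert-butyl(dimethyl)silyl]oxy}methyl)-6-ethenyl-6-(hydroxymethyl)-4,4-dimethylcyclohex-2-en-1-one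
Product: 26 [(1S,6S)-6-({[tert-butyl(dimethyl)silyl]oxy}methyl)-1-ethenyl-5,5-dimethyl-2-oxocyclohex-3-en-1-yl]methyl prop-2-enoate
Conditions: acryloyl chloride, i-Pr2NEt, CH2Cl2, −20 °C
Reagents that add atoms: acryloyl chloride, C=CC(=O)Cl
Why: O-acylation of the neopentyl primary alcohol under mild amine base caps O11 before O17 is released and brings in C10, C8 and the second alkene for metathesis.

Step 17
Reactants: 26 [(1S,6S)-6-({[tert-butyl(dimethyl)silyl]oxy}methyl)-1-ethenyl-5,5-dimethyl-2-oxocyclohex-3-en-1-yl]methyl prop-2-enoate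
Product: 28 [(1S,2S,5S)-2-ethenyl-8,8-dimethyl-3-oxo-6-oxabicyclo[3.2.1]octan-2-yl]methyl prop-2-enoate, via hydroxy enone 27 (not isolated)
Conditions: HF (48% aq), MeCN, 0 °C → rt; then TsOH·H2O (cat.), CH2Cl2, rt
Reagents that add atoms: none
Why: desilylation frees the C18 hydroxyl, which adds intramolecularly (5-exo oxa-Michael) to enone carbon C16 to close ring D; the one-carbon link to C19 allows only the cis bridge, so C16 forms with the configuration dictated by C19, and the distant acrylate is out of reach.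

Step 18
Reactants: 28 [(1S,2S,5S)-2-ethenyl-8,8-dimethyl-3-oxo-6-oxabicyclo[3.2.1]octan-2-yl]methyl prop-2-enoate
Product: 29 (1S,2S,5S)-8,8-dimethyl-2'H-spiro[6-oxabicyclo[3.2.1]octane-2,3'-pyran]-3,6'-dione
Conditions: second-generation Grubbs catalyst RuCl2(=CHPh)(H2IMes)(PCy3) (5 mol %), toluene, 80 °C, 0.005 M
Reagents that add atoms: none
Why: ring-closing metathesis between the C13 vinyl group and the acrylate forms C7=C8 and closes ring B as a six-membered α,β-unsaturated lactone with loss of ethene, the geminal substitution at C13 favouring closure.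

Step 19
Reactants: 30 methyl (2S)-3-hydroxy-2-methylpropanoate
Product: 31 methyl (2S)-3-{[tert-butyl(diphenyl)silyl]oxy}-2-methylpropanoate
Conditions: TBDPSCl, imidazole, DMF, rt
Reagents that add atoms: tert-butyldiphenylsilyl chloride, CC(C)(C)[Si](Cl)(c1ccccc1)c1ccccc1
Why: silyl protection of the Roche ester, which supplies C1–C3 with C2 already in the required configuration; the robust silyl ether survives the later acidic and organometallic steps.

Step 20
Reactants: 31 methyl (2S)-3-{[tert-butyl(diphenyl)silyl]oxy}-2-methylpropanoate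
Product: 32 (2S)-3-{[tert-butyl(diphenyl)silyl]oxy}-N-methoxy-N,2-dimethylpropanamide
Conditions: MeNH(OMe)·HCl, i-PrMgCl, THF, −20 → 0 °C
Reagents that add atoms: N,O-dimethylhydroxylamine hydrochloride, CNOC.Cl
Why: Weinreb amide formation by the chloromagnesium amide, which acylates faster than it enolises the α-stereocentre.

Step 21
Reactants: 32 (2S)-3-{[tert-butyl(diphenyl)silyl]oxy}-N-methoxy-N,2-dimethylpropanamide
Product: 33 (3S)-4-{[tert-butyl(diphenyl)silyl]oxy}-3-methylbutan-2-one
Conditions: MeMgBr, THF, 0 °C; HCl (1 M aq), 0 °C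
Reagents that add atoms: methylmagnesium bromide, C[Mg]Br
Why: Grignard addition to the Weinreb amide stops at the ketone through the stable magnesium chelate; the carbonyl carbon becomes C4 and the new methyl becomes C9.

Step 22
Reactants: 33 (3S)-4-{[tert-butyl(diphenyl)silyl]oxy}-3-methylbutan-2-one
Product: 35 (3S)-4-{[tert-butyl(diphenyl)silyl]oxy}-3-methylbut-1-en-2-yl trifluoromethanesulfonate, via potassium enolate 34 (not isolated)
Conditions: KN(SiMe3)2, THF, −78 °C; PhNTf2, −78 → 0 °C
Reagents that add atoms: N-phenylbis(trifluoromethanesulfonimide), O=S(=O)(N(c1ccccc1)S(=O)(=O)C(F)(F)F)C(F)(F)F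
Why: kinetic enolisation on the less hindered methyl side, which leaves the C2 stereocentre untouched, followed by O-triflation to the 1,1-disubstituted vinyl triflate.

Step 23
Reactants: 35 (3S)-4-{[tert-butyl(diphenyl)silyl]oxy}-3-methylbut-1-en-2-yl trifluoromethanesulfonate
Product: 36 tert-butyl{[(2R)-4-ethoxy-2-methyl-3-methylidenepent-4-en-1-yl]oxy}diphenylsilane
Conditions: tributyl(1-ethoxyvinyl)stannane, Pd(PPh3)4 (5 mol %), LiCl, THF, 65 °C; chromatography on Et3N-deactivated silica
Reagents that add atoms: tributyl(1-ethoxyvinyl)stannane, CCCC[Sn](CCCC)(CCCC)C(=C)OCC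
Why: Stille coupling of the vinyl triflate with the α-ethoxyvinylstannane on zerovalent palladium (chloride assists transmetallation) gives the 2-ethoxy-3-alkyl-1,3-diene that carries C4, C5, C6 and C9.

Step 24
Reactants: 29 (1S,2S,5S)-8,8-dimethyl-2'H-spiro[6-oxabicyclo[3.2.1]octane-2,3'-pyran]-3,6'-dione; 36 tert-butyl{[(2R)-4-ethoxy-2-methyl-3-methylidenepent-4-en-1-yl]oxy}diphenylsilane
Product: 38 5-oxo tetracycle (target skeleton with C5=O and C3 as CH2OSi(t-Bu)Ph2; C2 R C4 R C7 R C8 S C13 S C16 S C19 S), via enol ether cycloadduct 37 (not isolated)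
Conditions: 36 (2 equiv), BHT (trace), CH2Cl2, 1.3 GPa, 40 °C; then HCl (1 M aq), THF, rt, held until C4 has equilibrated
Reagents that add atoms: water, O
Why: normal-demand Diels–Alder reaction accelerated by pressure instead of acid, so the enol ether diene survives; the C5 ethoxy group puts the largest HOMO coefficient on C6, so C6 bonds to the lactone β-carbon C7 and C9 to C8, suprafacial addition to the ring-locked cis alkene makes the ring A/B fusion cis, the diene is expected to approach the face of C7=C8 flanked by the flat C14 carbonyl and not the C19/C18/C20 side, and acid hydrolysis of the enol ether with enolisation toward C4 should leave the side chain equatorial, anti to the axial C10 on C8.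

Step 25
Reactants: 38 5-oxo tetracycle
Product: 40 silyl ether of the C3 alcohol (target skeleton with C3 as CH2OSi(t-Bu)Ph2), via tosylhydrazone 39 (not isolated)
Conditions: TsNHNH2 (1.05 equiv), EtOH, rt; evaporate; catecholborane, CHCl3, 0 °C; NaOAc·3H2O, reflux
Reagents that add atoms: none
Why: ketone deoxygenation through the tosylhydrazone, which should form at the less hindered C5 ketone (C14 sits beside the quaternary C13); hydride adds to C=N and acetate-induced loss of sulfinate and N2 leaves CH2 without any enolisation, so C4 and C8 keep their configurations.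

Step 26
Reactants: 40 silyl ether of the C3 alcohol
Product: 41 C3 primary alcohol (target with CH2OH in place of CO2H)
Conditions: HF·pyridine, THF/pyridine, 0 °C → rt
Reagents that add atoms: none
Why: fluoride cleavage of the silyl ether under buffered, non-basic conditions that neither epimerise C8 nor open the lactone.

Step 27
Reactants: 41 C3 primary alcohol
Product: 42 CNP0152427.1 (C2 R, C4 R, C7 R, C8 S, C13 S, C16 S, C19 S)
Conditions: TEMPO (cat.), PhI(OAc)2, MeCN/H2O, rt
Reagents that add atoms: water, O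
Why: oxoammonium-mediated oxidation of the primary alcohol through the aldehyde hydrate to the acid under near-neutral conditions, which avoids epimerisation at C2 and leaves ketone, lactone and ether untouched.

Compound list
1 | 1,3-dithiane | C1CSCSC1 | starting material
2 | 2-(2-bromoethyl)-1,3-dioxolane | BrCCC1OCCO1 | starting material
3 | 2-lithio-1,3-dithiane | [Li]C1SCCCS1 | intermediate
4 | 2-[2-(1,3-dioxolan-2-yl)ethyl]-1,3-dithiane | C1CSC(CCC2OCCO2)SC1 | intermediate
5 | 1-bromo-3-methylbut-2-ene | CC(C)=CCBr | starting material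
6 | 2-lithio-2-[2-(1,3-dioxolan-2-yl)ethyl]-1,3-dithiane | [Li]C1(CCC2OCCO2)SCCCS1 | intermediate
7 | 2-[2-(1,3-dioxolan-2-yl)ethyl]-2-(3-methylbut-2-en-1-yl)-1,3-dithiane | CC(C)=CCC1(CCC2OCCO2)SCCCS1 | intermediate
8 | 3-[2-(3-methylbut-2-en-1-yl)-1,3-dithian-2-yl]propanal | O=CCCC1(CC=C(C)C)SCCCS1 | intermediate
9 | 3-[2-(3-methylbut-2-en-1-yl)-1,3-dithian-2-yl]propanoic acid | OC(=O)CCC1(CC=C(C)C)SCCCS1 | intermediate
10 | 3-[2-(3-methylbut-2-en-1-yl)-1,3-dithian-2-yl]propanoyl chloride (key-step precursor) | ClC(=O)CCC1(SCCCS1)CC=C(C)C | intermediate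
11 | aldoketene from 10 | O=C=CCC1(SCCCS1)CC=C(C)C | intermediate
12 | meso 7,7-dimethylspiro[bicyclo[3.1.1]heptane-3,2'-[1,3]dithian]-6-one (key-step product) | O=C1[C@@H]2CC3(SCCCS3)C[C@H]1C2(C)C | intermediate
13 | meso 7,7-dimethylbicyclo[3.1.1]heptane-3,6-dione | O=C1[C@@H]2CC(=O)C[C@H]1C2(C)C | intermediate
14 | (1R,5S)-8,8-dimethyl-6-oxabicyclo[3.2.1]octane-3,7-dione | O=C1C[C@@H]2OC(=O)[C@H](C1)C2(C)C | intermediate
15 | DBU-H+ salt of (1R)-2,2-dimethyl-5-oxocyclohex-3-ene-1-carboxylate | [O-]C(=O)[C@@H]1CC(=O)C=CC1(C)C.C1CCC2=[NH+]CCCN2CC1 | intermediate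
16 | methyl (1R)-2,2-dimethyl-5-oxocyclohex-3-ene-1-carboxylate | COC(=O)[C@@H]1CC(=O)C=CC1(C)C | intermediate
17 | (5R)-5-(hydroxymethyl)-4,4-dimethylcyclohex-2-en-1-ol, C1 epimers | OC[C@@H]1CC(O)C=CC1(C)C | intermediate
18 | (5R)-5-({[tert-butyl(dimethyl)silyl]oxy}methyl)-4,4-dimethylcyclohex-2-en-1-ol | CC(C)(C)[Si](C)(C)OC[C@@H]1CC(O)C=CC1(C)C | intermediate
19 | (5R)-5-({[tert-butyl(dimethyl)silyl]oxy}methyl)-4,4-dimethylcyclohex-2-en-1-one | CC(C)(C)[Si](C)(C)OC[C@@H]1CC(=O)C=CC1(C)C | intermediate
20 | lithium C13=C14 enolate of 19 | CC(C)(C)[Si](C)(C)OC[C@@H]1C=C(O[Li])C=CC1(C)C | intermediate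
21 | (5R)-5-({[tert-butyl(dimethyl)silyl]oxy}methyl)-6-(1-hydroxyethyl)-4,4-dimethylcyclohex-2-en-1-one, epimers at C6 and the carbinol | CC(C)(C)[Si](C)(C)OC[C@@H]1C(C(C)O)C(=O)C=CC1(C)C | intermediate
22 | methanesulfonate of 21 | CC(C)(C)[Si](C)(C)OC[C@@H]1C(C(C)OS(C)(=O)=O)C(=O)C=CC1(C)C | intermediate
23 | (5S,6E)-5-({[tert-butyl(dimethyl)silyl]oxy}methyl)-6-ethylidene-4,4-dimethylcyclohex-2-en-1-one | CC(C)(C)[Si](C)(C)OC[C@@H]1/C(=C\C)C(=O)C=CC1(C)C | intermediate
24 | lithium trienolate of 23 (6-ethenyl, C13=C14 enolate) | CC(C)(C)[Si](C)(C)OC[C@@H]1C(C=C)=C(O[Li])C=CC1(C)C | intermediate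
25 | (5S,6S)-5-({[tert-butyl(dimethyl)silyl]oxy}methyl)-6-ethenyl-6-(hydroxymethyl)-4,4-dimethylcyclohex-2-en-1-one | CC(C)(C)[Si](C)(C)OC[C@@H]1[C@](CO)(C=C)C(=O)C=CC1(C)C | intermediate
26 | [(1S,6S)-6-({[tert-butyl(dimethyl)silyl]oxy}methyl)-1-ethenyl-5,5-dimethyl-2-oxocyclohex-3-en-1-yl]methyl prop-2-enoate | CC(C)(C)[Si](C)(C)OC[C@@H]1[C@](COC(=O)C=C)(C=C)C(=O)C=CC1(C)C | intermediate
27 | [(1S,6S)-1-ethenyl-6-(hydroxymethyl)-5,5-dimethyl-2-oxocyclohex-3-en-1-yl]methyl prop-2-enoate | OC[C@@H]1[C@](COC(=O)C=C)(C=C)C(=O)C=CC1(C)C | intermediate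
28 | [(1S,2S,5S)-2-ethenyl-8,8-dimethyl-3-oxo-6-oxabicyclo[3.2.1]octan-2-yl]methyl prop-2-enoate | C=CC(=O)OC[C@@]1(C=C)C(=O)C[C@@H]2OC[C@H]1C2(C)C | intermediate
29 | (1S,2S,5S)-8,8-dimethyl-2'H-spiro[6-oxabicyclo[3.2.1]octane-2,3'-pyran]-3,6'-dione (rings B, C, D) | C1=CC(=O)OC[C@]12C(=O)C[C@@H]3OC[C@H]2C3(C)C | intermediate
30 | methyl (2S)-3-hydroxy-2-methylpropanoate | C[C@@H](CO)C(=O)OC | starting material
31 | methyl (2S)-3-{[tert-butyl(diphenyl)silyl]oxy}-2-methylpropanoate | C[C@@H](CO[Si](c1ccccc1)(c1ccccc1)C(C)(C)C)C(=O)OC | intermediate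
32 | (2S)-3-{[tert-butyl(diphenyl)silyl]oxy}-N-methoxy-N,2-dimethylpropanamide | C[C@@H](CO[Si](c1ccccc1)(c1ccccc1)C(C)(C)C)C(=O)N(C)OC | intermediate
33 | (3S)-4-{[tert-butyl(diphenyl)silyl]oxy}-3-methylbutan-2-one | C[C@@H](CO[Si](c1ccccc1)(c1ccccc1)C(C)(C)C)C(C)=O | intermediate
34 | potassium enolate of 33 (methyl side) | C[C@@H](CO[Si](c1ccccc1)(c1ccccc1)C(C)(C)C)C(=C)O[K] | intermediate
35 | (3S)-4-{[tert-butyl(diphenyl)silyl]oxy}-3-methylbut-1-en-2-yl trifluoromethanesulfonate | C[C@@H](CO[Si](c1ccccc1)(c1ccccc1)C(C)(C)C)C(=C)OS(=O)(=O)C(F)(F)F | intermediate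
36 | tert-butyl{[(2R)-4-ethoxy-2-methyl-3-methylidenepent-4-en-1-yl]oxy}diphenylsilane | C[C@@H](CO[Si](c1ccccc1)(c1ccccc1)C(C)(C)C)C(=C)C(=C)OCC | intermediate
37 | enol ether cycloadduct (target skeleton, C4=C5 with OEt on C5, C3 as CH2OSi(t-Bu)Ph2) | C[C@@H](CO[Si](c1ccccc1)(c1ccccc1)C(C)(C)C)C1=C(OCC)C[C@@H]2[C@H](C1)C(=O)OC[C@]21C(=O)C[C@@H]2OC[C@H]1C2(C)C | intermediate
38 | 5-oxo tetracycle (target skeleton, C5=O, C3 as CH2OSi(t-Bu)Ph2) | C[C@@H](CO[Si](c1ccccc1)(c1ccccc1)C(C)(C)C)[C@@H]1C(=O)C[C@@H]2[C@H](C1)C(=O)OC[C@]21C(=O)C[C@@H]2OC[C@H]1C2(C)C | intermediate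
39 | C5 tosylhydrazone of 38 | C[C@@H](CO[Si](c1ccccc1)(c1ccccc1)C(C)(C)C)[C@@H]1C(=NNS(=O)(=O)c3ccc(C)cc3)C[C@@H]2[C@H](C1)C(=O)OC[C@]21C(=O)C[C@@H]2OC[C@H]1C2(C)C | intermediate
40 | silyl ether of the C3 alcohol (target skeleton, C3 as CH2OSi(t-Bu)Ph2) | C[C@@H](CO[Si](c1ccccc1)(c1ccccc1)C(C)(C)C)[C@@H]1CC[C@@H]2[C@H](C1)C(=O)OC[C@]21C(=O)C[C@@H]2OC[C@H]1C2(C)C | intermediate
41 | C3 primary alcohol (target with CH2OH in place of CO2H) | C[C@@H](CO)[C@@H]1CC[C@@H]2[C@H](C1)C(=O)OC[C@]21C(=O)C[C@@H]2OC[C@H]1C2(C)C | intermediate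
42 | CNP0152427.1 | C[C@@H](C(=O)O)[C@@H]1CC[C@@H]2[C@H](C1)C(=O)OC[C@]21C(=O)C[C@@H]2OC[C@H]1C2(C)C | target

Total step count: 27. Longest linear sequence: 22 steps (steps 1–18 and 24–27 from 1,3-dithiane); the diene branch is 5 steps (19–23).

Steps most likely to fail

1. Step 24 (Diels–Alder). C7 is neopentylic and the enoate is a weak dienophile, so cycloaddition may be slower than diene decomposition, and discrimination between the two faces of C7=C8 may be incomplete. The fallback sets out from diene 36 and lactone 29 and returns at ketone 38, replacing the concerted cycloaddition by a Lewis-acid-triggered stepwise annulation. Diene 36 is hydrolysed (oxalic acid on wet silica, CH2Cl2) to (4R)-5-{[tert-butyl(diphenyl)silyl]oxy}-4-methyl-3-methylidenepentan-2-one F1. This is converted with TBSOTf and Et3N (CH2Cl2, 0 °C) into the silyl dienol ether tert-butyl{[(2R)-4-{[tert-butyl(dimethyl)silyl]oxy}-2-methyl-3-methylidenepent-4-en-1-yl]oxy}diphenylsilane F2. With 29 and EtAlCl2 (CH2Cl2, −78 → −20 °C), a Mukaiyama–Michael addition of C6 to C7 is followed by Michael closure of the lactone enolate carbon C8 onto C9, giving the silyl enol ether annulation product F3. Aqueous HCl in THF then gives 38.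

2. Step 15 (deconjugative hydroxymethylation). The trienolate may be attacked at its γ-terminus instead of C13, deprotonation of the E-configured methyl may be incomplete, formaldehyde may be lost by retro-aldol on work-up, and facial selectivity at C13 may erode. The fallback sets out from 23 and returns at 28, using an irreversible alkylation and changing the order of the ring D closure. Trienolate 24 (from 23 as in step 15) is alkylated at C13 with benzyl chloromethyl ether (THF/DMPU, −78 °C) to the benzyloxymethyl vinyl enone F4. HF (aq)/MeCN removes the silyl group to give the hydroxy enone F5, and catalytic TsOH closes ring D to the bicyclic benzyl ether F6. BCl3 with pentamethylbenzene (CH2Cl2, −78 °C) cleaves the benzyl ether to the bicyclic hydroxymethyl ketone F7. Acryloyl chloride with i-Pr2NEt then gives 28.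

3. Step 8 (desymmetrising Baeyer–Villiger). The catalyst may discriminate poorly between the two bridgehead migrations in this 2,4-bridged cyclobutanone, or the Lewis acid may promote oxidation at C14. The fallback sets out from 13 and returns at 16, replacing asymmetric catalysis by classical resolution. m-CPBA with NaHCO3 (CH2Cl2, 0 °C) gives the racemic keto lactone F8. DBU, then aqueous HCl, gives racemic 2,2-dimethyl-5-oxocyclohex-3-ene-1-carboxylic acid F9. Crystallisation with 1-phenylethylamine (whichever enantiomer gives the (R)-acid as the less soluble salt) gives the diastereomerically pure ammonium salt F10. Aqueous HCl liberates (1R)-2,2-dimethyl-5-oxocyclohex-3-ene-1-carboxylic acid F11, and MeI with K2CO3 in DMF gives 16.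

Further compounds
F1 | step 24 | (4R)-5-{[tert-butyl(diphenyl)silyl]oxy}-4-methyl-3-methylidenepentan-2-one | C[C@@H](CO[Si](c1ccccc1)(c1ccccc1)C(C)(C)C)C(=C)C(C)=O
F2 | step 24 | tert-butyl{[(2R)-4-{[tert-butyl(dimethyl)silyl]oxy}-2-methyl-3-methylidenepent-4-en-1-yl]oxy}diphenylsilane | C[C@@H](CO[Si](c1ccccc1)(c1ccccc1)C(C)(C)C)C(=C)C(=C)O[Si](C)(C)C(C)(C)C
F3 | step 24 | silyl enol ether annulation product (as 37 with OSi(t-Bu)Me2 on C5) | C[C@@H](CO[Si](c1ccccc1)(c1ccccc1)C(C)(C)C)C1=C(O[Si](C)(C)C(C)(C)C)C[C@@H]2[C@H](C1)C(=O)OC[C@]21C(=O)C[C@@H]2OC[C@H]1C2(C)C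
F4 | step 15 | (5S,6S)-6-[(benzyloxy)methyl]-5-({[tert-butyl(dimethyl)silyl]oxy}methyl)-6-ethenyl-4,4-dimethylcyclohex-2-en-1-one | CC(C)(C)[Si](C)(C)OC[C@@H]1[C@](COCc2ccccc2)(C=C)C(=O)C=CC1(C)C
F5 | step 15 | (5S,6S)-6-[(benzyloxy)methyl]-6-ethenyl-5-(hydroxymethyl)-4,4-dimethylcyclohex-2-en-1-one | OC[C@@H]1[C@](COCc2ccccc2)(C=C)C(=O)C=CC1(C)C
F6 | step 15 | (1S,2S,5S)-2-[(benzyloxy)methyl]-2-ethenyl-8,8-dimethyl-6-oxabicyclo[3.2.1]octan-3-one | C(OC[C@@]1(C=C)C(=O)C[C@@H]2OC[C@H]1C2(C)C)c1ccccc1
F7 | step 15 | (1S,2S,5S)-2-ethenyl-2-(hydroxymethyl)-8,8-dimethyl-6-oxabicyclo[3.2.1]octan-3-one | OC[C@@]1(C=C)C(=O)C[C@@H]2OC[C@H]1C2(C)C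
F8 | step 8 | racemic 8,8-dimethyl-6-oxabicyclo[3.2.1]octane-3,7-dione | O=C1CC2OC(=O)C(C1)C2(C)C
F9 | step 8 | racemic 2,2-dimethyl-5-oxocyclohex-3-ene-1-carboxylic acid | OC(=O)C1CC(=O)C=CC1(C)C
F10 | step 8 | 1-phenylethylammonium (1R)-2,2-dimethyl-5-oxocyclohex-3-ene-1-carboxylate (one enantiomer of the amine, its configuration not encoded in the SMILES) | [O-]C(=O)[C@@H]1CC(=O)C=CC1(C)C.CC([NH3+])c1ccccc1
F11 | step 8 | (1R)-2,2-dimethyl-5-oxocyclohex-3-ene-1-carboxylic acid | OC(=O)[C@@H]1CC(=O)C=CC1(C)C
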